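**Retrosynthetic overview**

1. Numbering: tetralin C1 (side chain), C4 (methyl), C4a, C5 and C6 (hydroxyls), C7 (carboxyl), C8, C8a; ring A saturated, ring B aromatic; side chain C11 (on C1, carries a CH2OH) to C15 (methyl and CH2OH).
2. Feature: in ring B the run C8a–C8(H)–C7(CO2H)–C6(OH) is a latent 2-alkylfuran-4-carboxylate whose ring oxygen is the C6 oxygen, and C4a–C5 is a latent alkyne. Rings A and B are therefore closed together, last, by furan–ynal [4+2] cycloaddition and bridge opening of 27 (bonds C4a–C8a and C5–C6); the C5 formyl group then becomes the second phenol.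
3. Ynal 27 ⇐ terminal alkyne (formylation) ⇐ C4 aldehyde (one-carbon homologation) ⇐ C3 iodide + propanal RAMP hydrazone (sets C4).
4. The C1–C11 bond with both stereocentres ⇐ dual iridium/enamine allylation of chain aldehyde 9 with racemic furyl vinyl carbinol 12, then hydroboration of the vinyl group (C2, C3).
5. 9 ⇐ methyl (R)-3-hydroxy-2-methylpropanoate (C15) + pentenyl Grignard reagent; 12 ⇐ methyl furan-3-carboxylate (formylation, vinyl addition).

Key step: step 17

Assumption: in step 8 the (R)-configured phosphoramidite–olefin ligand is taken to give the 1S centre; this centre is set by the ligand alone, so if a trial on the parent phenyl vinyl carbinol shows the opposite sense, the (S)-ligand is used and nothing else changes.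

Abbreviations: TBS = tert-butyldimethylsilyl; RAMP = (R)-1-amino-2-(methoxymethyl)pyrrolidine.

**Route**

Step 1
Reactants: 1 methyl (R)-3-hydroxy-2-methylpropanoate
Product: 2 methyl (R)-3-(tert-butyldimethylsilyloxy)-2-methylpropanoate
Conditions: TBSCl, imidazole, CH2Cl2, 0 °C → rt
Reagents that add atoms: tert-butyldimethylsilyl chloride, CC(C)(C)[Si](C)(C)Cl
Why: Imidazole-promoted silylation of the primary alcohol protects the future C15 hydroxymethyl group without touching the stereocentre.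

Step 2
Reactants: 2 methyl (R)-3-(tert-butyldimethylsilyloxy)-2-methylpropanoate
Product: 3 (S)-3-(tert-butyldimethylsilyloxy)-2-methylpropan-1-ol
Conditions: i-Bu2AlH, CH2Cl2, −78 → 0 °C
Reagents that add atoms: none
Why: Hydride reduction of the ester to the primary alcohol should proceed without enolisation, so the C15 centre is kept (the descriptor changes only by priority).

Step 3
Reactants: 3 (S)-3-(tert-butyldimethylsilyloxy)-2-methylpropan-1-ol
Product: 4 (R)-3-(tert-butyldimethylsilyloxy)-2-methylpropyl 4-methylbenzenesulfonate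
Conditions: TsCl, Et3N, DMAP (cat.), CH2Cl2, 0 °C → rt
Reagents that add atoms: 4-methylbenzenesulfonyl chloride, Cc1ccc(cc1)S(=O)(=O)Cl
Why: Tosylation of the primary alcohol gives the leaving group for the sp3–sp3 coupling.

Step 4
Reactants: 4 (R)-3-(tert-butyldimethylsilyloxy)-2-methylpropyl 4-methylbenzenesulfonate; 5 5-bromopent-1-ene
Product: 7 (S)-tert-butyldimethyl[(2-methyloct-7-en-1-yl)oxy]silane, via pent-4-enylmagnesium bromide 6 (not isolated)
Conditions: 5, Mg, THF, reflux; then 4, Li2CuCl4 (cat.), THF, −20 °C → rt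
Reagents that add atoms: none
Why: Copper-catalysed Grignard coupling with a primary tosylate (Fouquet–Schlosser/Kochi type) joins C14 to C13 at a carbon next to, not at, the stereocentre.

Step 5
Reactants: 7 (S)-tert-butyldimethyl[(2-methyloct-7-en-1-yl)oxy]silane
Product: 9 (S)-7-(tert-butyldimethylsilyloxy)-6-methylheptanal, via ozonide 8 (not isolated)
Conditions: O3, CH2Cl2, −78 °C; then PPh3, −78 °C → rt
Reagents that add atoms: ozone, [O-][O+]=O
Why: Ozonolysis with reductive work-up cleaves the terminal alkene to the aldehyde whose α-carbon is C11; the silyl ether is inert.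

Step 6
Reactants: 10 methyl furan-3-carboxylate
Product: 11 methyl 5-formylfuran-3-carboxylate
Conditions: POCl3, DMF, 0 → 60 °C; aq. NaOAc
Reagents that add atoms: N,N-dimethylformamide, CN(C)C=O (formyl carbon); water, O (formyl oxygen)
Why: Vilsmeier–Haack formylation should go to C5, the α-position whose σ-complex does not place positive charge on the ester-bearing carbon.

Step 7
Reactants: 11 methyl 5-formylfuran-3-carboxylate
Product: 12 methyl 5-(1-hydroxyprop-2-en-1-yl)furan-3-carboxylate (racemic)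
Conditions: CH2=CHMgBr, THF, −78 °C
Reagents that add atoms: vinylmagnesium bromide, C=C[Mg]Br
Why: Grignard 1,2-addition is far faster at the aldehyde than at the ester at −78 °C; the carbinol is used as the racemate because the next step is enantioconvergent.

Step 8
Reactants: 9 (S)-7-(tert-butyldimethylsilyloxy)-6-methylheptanal; 12 methyl 5-(1-hydroxyprop-2-en-1-yl)furan-3-carboxylate
Product: 14 methyl 5-[(3S,4S,8S)-9-(tert-butyldimethylsilyloxy)-4-(hydroxymethyl)-8-methylnon-1-en-3-yl]furan-3-carboxylate, via aldehyde 13 (not isolated)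
Conditions: 9 (1.5 equiv.), [Ir(cod)Cl]2 (cat.), (R)-BINOL-derived N-dibenz[b,f]azepinyl phosphoramidite (phosphoramidite–olefin ligand, cat.), (R)-α,α-bis[3,5-bis(trifluoromethyl)phenyl]prolinol trimethylsilyl ether (cat.), (MeO)2P(O)OH (cat.), ClCH2CH2Cl, 25 °C; then NaBH4, MeOH, 0 °C
Reagents that add atoms: none
Why: Stereodivergent dual iridium/enamine α-allylation of a linear aldehyde: racemic 12 ionises to an iridium π-allyl whose ligand fixes the furyl-bearing C1 whatever the carbinol configuration, the E-enamine of 9 with the R prolinol ether is attacked on the face away from the diarylsilyloxymethyl group and so fixes C11 as S, and immediate borohydride reduction of 13 removes the epimerisable α-centre.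

Step 9
Reactants: 14 methyl 5-[(3S,4S,8S)-9-(tert-butyldimethylsilyloxy)-4-(hydroxymethyl)-8-methylnon-1-en-3-yl]furan-3-carboxylate
Product: 15 methyl 5-[(3S,4S,8S)-9-(TBS-oxy)-4-(TBS-oxymethyl)-8-methylnon-1-en-3-yl]furan-3-carboxylate
Conditions: TBSCl, imidazole, DMF, rt
Reagents that add atoms: tert-butyldimethylsilyl chloride, CC(C)(C)[Si](C)(C)Cl
Why: Silylation of the primary alcohol makes the two side-chain hydroxyls one protecting-group class for a single late deprotection.

Step 10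
Reactants: 15 methyl 5-[(3S,4S,8S)-9-(TBS-oxy)-4-(TBS-oxymethyl)-8-methylnon-1-en-3-yl]furan-3-carboxylate
Product: 17 methyl 5-[(3S,4S,8S)-9-(TBS-oxy)-4-(TBS-oxymethyl)-1-hydroxy-8-methylnonan-3-yl]furan-3-carboxylate, via alkylborane 16 (not isolated)
Conditions: 9-BBN, THF, 0 °C → rt; then NaBO3·4H2O, H2O, rt
Reagents that add atoms: sodium perborate (tetrahydrate), [Na+].[O-]OB=O
Why: Anti-Markovnikov hydroboration–oxidation of the vinyl group gives the C3 alcohol; 9-BBN leaves the furan and ester alone and perborate oxidises the borane without hydrolysing the ester.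

Step 11
Reactants: 17 methyl 5-[(3S,4S,8S)-9-(TBS-oxy)-4-(TBS-oxymethyl)-1-hydroxy-8-methylnonan-3-yl]furan-3-carboxylate
Product: 18 methyl 5-[(3S,4S,8S)-9-(TBS-oxy)-4-(TBS-oxymethyl)-1-iodo-8-methylnonan-3-yl]furan-3-carboxylate
Conditions: I2, PPh3, imidazole, CH2Cl2, 0 °C → rt
Reagents that add atoms: iodine, II
Why: Phosphine/iodine (Garegg–Samuelsson) iodination converts the primary alcohol into an unhindered primary iodide under neutral conditions.

Step 12
Reactants: 19 propanal; 20 (R)-1-amino-2-(methoxymethyl)pyrrolidine (RAMP)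
Product: 21 (R,E)-N-[2-(methoxymethyl)pyrrolidin-1-yl]propan-1-imine (propanal RAMP hydrazone)
Conditions: MgSO4, CH2Cl2, 0 °C → rt
Reagents that add atoms: none
Why: Hydrazone condensation gives the chiral propanal equivalent that will deliver C4, its methyl group and C4a.

Step 13
Reactants: 21 propanal RAMP hydrazone; 18 methyl 5-[(3S,4S,8S)-9-(TBS-oxy)-4-(TBS-oxymethyl)-1-iodo-8-methylnonan-3-yl]furan-3-carboxylate
Product: 23 RAMP hydrazone of methyl 5-[(2R,5S,6S,10S)-11-(TBS-oxy)-6-(TBS-oxymethyl)-2,10-dimethyl-1-oxoundecan-5-yl]furan-3-carboxylate, via lithio azaenolate 22 (not isolated)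
Conditions: 21 (1.3 equiv.), LiN(i-Pr)2, THF, 0 °C; then 18, −100 → −40 °C
Reagents that add atoms: none
Why: Enders RAMP-hydrazone α-alkylation: the chelated lithio azaenolate is alkylated by the primary iodide on the face left open by the methoxymethylpyrrolidine, so the R auxiliary sets C4 as R, and the low temperature keeps the furan ester out of reach.

Step 14
Reactants: 23 RAMP hydrazone of the C4 aldehyde
Product: 24 methyl 5-[(2R,5S,6S,10S)-11-(TBS-oxy)-6-(TBS-oxymethyl)-2,10-dimethyl-1-oxoundecan-5-yl]furan-3-carboxylate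
Conditions: CuCl2·2H2O, THF/aq. phosphate buffer (pH 7), 0 °C → rt
Reagents that add atoms: water, O
Why: Copper-assisted hydrolysis of the hydrazone at neutral pH should free the α-methyl aldehyde without epimerising C4 and without ozone, which the furan would not tolerate.

Step 15
Reactants: 24 methyl 5-[(2R,5S,6S,10S)-11-(TBS-oxy)-6-(TBS-oxymethyl)-2,10-dimethyl-1-oxoundecan-5-yl]furan-3-carboxylate
Product: 25 methyl 5-[(3R,6S,7S,11S)-12-(TBS-oxy)-7-(TBS-oxymethyl)-3,11-dimethyldodec-1-yn-6-yl]furan-3-carboxylate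
Conditions: MeC(O)C(N2)P(O)(OMe)2, K2CO3, MeOH, 0 °C → rt
Reagents that add atoms: dimethyl (1-diazo-2-oxopropyl)phosphonate, CC(=O)C(=[N+]=[N-])P(=O)(OC)OC
Why: Seyferth–Gilbert homologation with the Ohira–Bestmann reagent turns the aldehyde into the terminal alkyne C4a≡C5 under carbonate/methanol, conditions under which α-branched aldehydes normally keep their configuration and the methyl ester is unchanged.

Step 16
Reactants: 25 methyl 5-[(3R,6S,7S,11S)-12-(TBS-oxy)-7-(TBS-oxymethyl)-3,11-dimethyldodec-1-yn-6-yl]furan-3-carboxylate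
Product: 27 methyl 5-[(4R,7S,8S,12S)-13-(TBS-oxy)-8-(TBS-oxymethyl)-4,12-dimethyl-1-oxotridec-2-yn-7-yl]furan-3-carboxylate, via lithium acetylide 26 (not isolated)
Conditions: LiN(i-Pr)2 (1.05 equiv.), THF, −78 °C; DMF; inverse quench into aq. KH2PO4
Reagents that add atoms: N,N-dimethylformamide, CN(C)C=O
Why: Formylation of the lithium acetylide with DMF: the alkyne C–H is by far the most acidic site, the amide base does not add to the non-enolisable ester at −78 °C, and the buffered inverse quench frees the ynal without exposing the C4 hydrogen to base.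

Step 17
Reactants: 27 methyl 5-[(4R,7S,8S,12S)-13-(TBS-oxy)-8-(TBS-oxymethyl)-4,12-dimethyl-1-oxotridec-2-yn-7-yl]furan-3-carboxylate
Product: 29 methyl (5R,8S)-8-[(2S,6S)-1,7-bis(TBS-oxy)-6-methylheptan-2-yl]-4-formyl-3-hydroxy-5-methyl-5,6,7,8-tetrahydronaphthalene-2-carboxylate, via oxanorbornadiene 28 (not isolated)
Conditions: PhMe (0.01 M, degassed), BHT (cat.), sealed tube, 150 °C
Reagents that add atoms: none
Why: Thermal intramolecular Diels–Alder reaction of the furan (4π: C8a, C8, C7, C6) with the formyl-activated alkyne (2π: C4a≡C5), the known furan/alkynyl-carbonyl cycloaddition–aromatisation route to phenols. Ring A closes as a six-membered carbocycle by the C4a–C8a bond through the four-carbon tether C1–C4 attached at the diene terminus, and ring B closes at the same time by the C5–C6 bond as the oxygen-bridged cyclohexadiene 28. Heterolysis of the tertiary, doubly allylic C8a–O bond and loss of the C6 proton then give the C6 phenol, whose hydrogen bonds to the flanking formyl and ester groups make the cascade irreversible. No stereocentre is created, because both bridgeheads of 28 become sp2, so the furan face that is attacked does not matter. Regiochemistry is the only selectivity needed and is fixed by the tether (formyl on C5) and by C6 being the only bridgehead with a hydrogen (oxygen stays on C6), while branching at both tether ends (C1 and C4) favours the folded reactive conformer. The neutral, base-free medium protects the C4 hydrogen (propargylic to the ynal before, γ to the unsaturated aldehyde after cycloaddition) and the C1 centre.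

Step 18
Reactants: 29 methyl (5R,8S)-8-[(2S,6S)-1,7-bis(TBS-oxy)-6-methylheptan-2-yl]-4-formyl-3-hydroxy-5-methyl-5,6,7,8-tetrahydronaphthalene-2-carboxylate
Product: 31 methyl (5R,8S)-8-[(2S,6S)-1,7-bis(TBS-oxy)-6-methylheptan-2-yl]-3,4-dihydroxy-5-methyl-5,6,7,8-tetrahydronaphthalene-2-carboxylate, via aryl formate 30 (not isolated)
Conditions: H2O2 (30% aq.), NaOH, THF/H2O, 0 °C, Ar; then aq. Na2S2O3, KH2PO4
Reagents that add atoms: hydrogen peroxide, OO
Why: Dakin oxidation: hydroperoxide adds to the aldehyde, the aryl group migrates with the help of the ortho phenoxide, and the aryl formate is hydrolysed in the flask to the C5 phenol; cold, oxygen-free conditions limit further oxidation of the catechol.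

Step 19
Reactants: 31 methyl (5R,8S)-8-[(2S,6S)-1,7-bis(TBS-oxy)-6-methylheptan-2-yl]-3,4-dihydroxy-5-methyl-5,6,7,8-tetrahydronaphthalene-2-carboxylate
Product: 32 methyl (5R,8S)-8-[(2S,6S)-1,7-dihydroxy-6-methylheptan-2-yl]-3,4-dihydroxy-5-methyl-5,6,7,8-tetrahydronaphthalene-2-carboxylate
Conditions: HF·pyridine, THF/pyridine, 0 °C → rt
Reagents that add atoms: none
Why: Fluoride-mediated cleavage of both primary silyl ethers under non-basic conditions spares the methyl ester and the catechol.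

Step 20
Reactants: 32 methyl (5R,8S)-8-[(2S,6S)-1,7-dihydroxy-6-methylheptan-2-yl]-3,4-dihydroxy-5-methyl-5,6,7,8-tetrahydronaphthalene-2-carboxylate
Product: 33 (5R,8S)-8-[(2S,6S)-1,7-dihydroxy-6-methylheptan-2-yl]-3,4-dihydroxy-5-methyl-5,6,7,8-tetrahydronaphthalene-2-carboxylic acid (target)
Conditions: LiOH, THF/MeOH/H2O (degassed), 50 °C, Ar; then 1 M HCl to pH 2
Reagents that add atoms: lithium hydroxide, [Li+].[OH-]
Why: Saponification of the salicylate-type methyl ester under exclusion of oxygen, then acidification, should give the free acid with no stereocentre at risk (none is α to a carbonyl).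

**Compound list**

1 | methyl (R)-3-hydroxy-2-methylpropanoate | C[C@H](CO)C(=O)OC | starting material
2 | methyl (R)-3-(tert-butyldimethylsilyloxy)-2-methylpropanoate | C[C@H](CO[Si](C)(C)C(C)(C)C)C(=O)OC | intermediate
3 | (S)-3-(tert-butyldimethylsilyloxy)-2-methylpropan-1-ol | C[C@H](CO[Si](C)(C)C(C)(C)C)CO | intermediate
4 | (R)-3-(tert-butyldimethylsilyloxy)-2-methylpropyl 4-methylbenzenesulfonate | C[C@H](CO[Si](C)(C)C(C)(C)C)COS(=O)(=O)c1ccc(C)cc1 | intermediate
5 | 5-bromopent-1-ene | BrCCCC=C | starting material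
6 | pent-4-enylmagnesium bromide | C=CCCC[Mg]Br | intermediate
7 | (S)-tert-butyldimethyl[(2-methyloct-7-en-1-yl)oxy]silane | C[C@H](CO[Si](C)(C)C(C)(C)C)CCCCC=C | intermediate
8 | 3-[(5S)-6-(tert-butyldimethylsilyloxy)-5-methylhexyl]-1,2,4-trioxolane (ozonide) | C[C@H](CO[Si](C)(C)C(C)(C)C)CCCCC1OCOO1 | intermediate
9 | (S)-7-(tert-butyldimethylsilyloxy)-6-methylheptanal | C[C@H](CO[Si](C)(C)C(C)(C)C)CCCCC=O | intermediate
10 | methyl furan-3-carboxylate | COC(=O)c1ccoc1 | starting material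
11 | methyl 5-formylfuran-3-carboxylate | COC(=O)c1coc(C=O)c1 | intermediate
12 | methyl 5-(1-hydroxyprop-2-en-1-yl)furan-3-carboxylate (racemic) | COC(=O)c1coc(C(O)C=C)c1 | intermediate
13 | methyl 5-[(3S,4S,8S)-9-(TBS-oxy)-4-formyl-8-methylnon-1-en-3-yl]furan-3-carboxylate | C[C@H](CO[Si](C)(C)C(C)(C)C)CCC[C@H](C=O)[C@H](C=C)c1cc(C(=O)OC)co1 | intermediate
14 | methyl 5-[(3S,4S,8S)-9-(TBS-oxy)-4-(hydroxymethyl)-8-methylnon-1-en-3-yl]furan-3-carboxylate | C[C@H](CO[Si](C)(C)C(C)(C)C)CCC[C@H](CO)[C@H](C=C)c1cc(C(=O)OC)co1 | intermediate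
15 | methyl 5-[(3S,4S,8S)-9-(TBS-oxy)-4-(TBS-oxymethyl)-8-methylnon-1-en-3-yl]furan-3-carboxylate | C[C@H](CO[Si](C)(C)C(C)(C)C)CCC[C@H](CO[Si](C)(C)C(C)(C)C)[C@H](C=C)c1cc(C(=O)OC)co1 | intermediate
16 | B-alkyl-9-borabicyclo[3.3.1]nonane from 15 (boron on C3) | C[C@H](CO[Si](C)(C)C(C)(C)C)CCC[C@H](CO[Si](C)(C)C(C)(C)C)[C@H](CCB1C2CCCC1CCC2)c1cc(C(=O)OC)co1 | intermediate
17 | methyl 5-[(3S,4S,8S)-9-(TBS-oxy)-4-(TBS-oxymethyl)-1-hydroxy-8-methylnonan-3-yl]furan-3-carboxylate | C[C@H](CO[Si](C)(C)C(C)(C)C)CCC[C@H](CO[Si](C)(C)C(C)(C)C)[C@H](CCO)c1cc(C(=O)OC)co1 | intermediate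
18 | methyl 5-[(3S,4S,8S)-9-(TBS-oxy)-4-(TBS-oxymethyl)-1-iodo-8-methylnonan-3-yl]furan-3-carboxylate | C[C@H](CO[Si](C)(C)C(C)(C)C)CCC[C@H](CO[Si](C)(C)C(C)(C)C)[C@H](CCI)c1cc(C(=O)OC)co1 | intermediate
19 | propanal | CCC=O | starting material
20 | (R)-1-amino-2-(methoxymethyl)pyrrolidine (RAMP) | COC[C@H]1CCCN1N | starting material
21 | (R,E)-N-[2-(methoxymethyl)pyrrolidin-1-yl]propan-1-imine | CC/C=N/N1CCC[C@@H]1COC | intermediate
22 | lithio azaenolate of 21 | C/C=C/N([Li])N1CCC[C@@H]1COC | intermediate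
23 | RAMP hydrazone (E) of aldehyde 24 | C[C@H](CO[Si](C)(C)C(C)(C)C)CCC[C@H](CO[Si](C)(C)C(C)(C)C)[C@H](CC[C@@H](C)/C=N/N1CCC[C@@H]1COC)c1cc(C(=O)OC)co1 | intermediate
24 | methyl 5-[(2R,5S,6S,10S)-11-(TBS-oxy)-6-(TBS-oxymethyl)-2,10-dimethyl-1-oxoundecan-5-yl]furan-3-carboxylate | C[C@H](CO[Si](C)(C)C(C)(C)C)CCC[C@H](CO[Si](C)(C)C(C)(C)C)[C@H](CC[C@@H](C)C=O)c1cc(C(=O)OC)co1 | intermediate
25 | methyl 5-[(3R,6S,7S,11S)-12-(TBS-oxy)-7-(TBS-oxymethyl)-3,11-dimethyldodec-1-yn-6-yl]furan-3-carboxylate | C[C@H](CO[Si](C)(C)C(C)(C)C)CCC[C@H](CO[Si](C)(C)C(C)(C)C)[C@H](CC[C@@H](C)C#C)c1cc(C(=O)OC)co1 | intermediate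
26 | lithium acetylide of 25 | C[C@H](CO[Si](C)(C)C(C)(C)C)CCC[C@H](CO[Si](C)(C)C(C)(C)C)[C@H](CC[C@@H](C)C#C[Li])c1cc(C(=O)OC)co1 | intermediate
27 | methyl 5-[(4R,7S,8S,12S)-13-(TBS-oxy)-8-(TBS-oxymethyl)-4,12-dimethyl-1-oxotridec-2-yn-7-yl]furan-3-carboxylate (key-step precursor) | C[C@H](CO[Si](C)(C)C(C)(C)C)CCC[C@H](CO[Si](C)(C)C(C)(C)C)[C@H](CC[C@@H](C)C#CC=O)c1cc(C(=O)OC)co1 | intermediate
28 | oxygen-bridged cycloadduct: ring A closed, O bridge C8a–C6, C4a=C5(CHO) and C7(CO2Me)=C8 double bonds, either bridgehead configuration | C[C@H](CO[Si](C)(C)C(C)(C)C)CCC[C@H](CO[Si](C)(C)C(C)(C)C)[C@@H]1CC[C@@H](C)C2=C(C=O)C3OC12C=C3C(=O)OC | intermediate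
29 | methyl (5R,8S)-8-[(2S,6S)-1,7-bis(TBS-oxy)-6-methylheptan-2-yl]-4-formyl-3-hydroxy-5-methyl-5,6,7,8-tetrahydronaphthalene-2-carboxylate (key-step product) | C[C@H](CO[Si](C)(C)C(C)(C)C)CCC[C@H](CO[Si](C)(C)C(C)(C)C)[C@@H]1CC[C@@H](C)c2c1cc(C(=O)OC)c(O)c2C=O | intermediate
30 | C5 formate ester of 31 | C[C@H](CO[Si](C)(C)C(C)(C)C)CCC[C@H](CO[Si](C)(C)C(C)(C)C)[C@@H]1CC[C@@H](C)c2c1cc(C(=O)OC)c(O)c2OC=O | intermediate
31 | methyl (5R,8S)-8-[(2S,6S)-1,7-bis(TBS-oxy)-6-methylheptan-2-yl]-3,4-dihydroxy-5-methyl-5,6,7,8-tetrahydronaphthalene-2-carboxylate | C[C@H](CO[Si](C)(C)C(C)(C)C)CCC[C@H](CO[Si](C)(C)C(C)(C)C)[C@@H]1CC[C@@H](C)c2c1cc(C(=O)OC)c(O)c2O | intermediate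
32 | methyl (5R,8S)-8-[(2S,6S)-1,7-dihydroxy-6-methylheptan-2-yl]-3,4-dihydroxy-5-methyl-5,6,7,8-tetrahydronaphthalene-2-carboxylate | C[C@H](CO)CCC[C@H](CO)[C@@H]1CC[C@@H](C)c2c1cc(C(=O)OC)c(O)c2O | intermediate
33 | (5R,8S)-8-[(2S,6S)-1,7-dihydroxy-6-methylheptan-2-yl]-3,4-dihydroxy-5-methyl-5,6,7,8-tetrahydronaphthalene-2-carboxylic acid | C[C@H](CO)CCC[C@H](CO)[C@@H]1CC[C@@H](C)c2c1cc(C(=O)O)c(O)c2O | target

**Step count and risks**

Total steps: 20. Longest linear sequence: 17 steps (steps 1–5, 8–11, 13–20, from compound 1).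

Step 17 (key step). What may go wrong: cycloaddition of the ester-deactivated furan across the four-carbon tether may be slower than thermal oligomerisation of the ynal, or the bridged adduct may revert instead of opening. Fallback, from 25 back to 31: the lithium acetylide of 25 is acylated with N-methoxy-N-methylacetamide to the methyl ynone F1. Me2AlCl (CH2Cl2, −78 → −20 °C) then drives the same furan–alkyne cycloaddition and bridge opening at low temperature through carbonyl complexation, giving the 5-acetyl-6-hydroxy tetralin ester F2. Alkaline H2O2 (Dakin oxidation of the ortho-hydroxyaryl ketone) replaces the acetyl group by the C5 hydroxyl and gives 31.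

Step 8. What may go wrong: slow ionisation of the electron-poor furyl carbinol at iridium, or loss of the C11 configuration by epimerisation of aldehyde 13 before reduction. Fallback, from 9 and 10 back to 17: 9 is α-hydroxymethylated under enamine catalysis (aqueous formaldehyde, (S)-α,α-diphenylprolinol trimethylsilyl ether, toluene/pH 7 buffer), which sets C11 and gives the hydroxymethyl aldehyde F3. Without purification, Wittig reaction with (triphenylphosphoranylidene)acetaldehyde gives the (E)-enal F4, and silylation (TBSCl, imidazole) gives the bis-silyl enal F5. Separately, 10 is borylated at C5 ([Ir(cod)OMe]2, 4,4'-di-tert-butyl-2,2'-bipyridine, B2pin2) to the pinacol boronate F6. Rhodium/chiral-diene-catalysed conjugate addition of F6 to F5 ([RhCl(C2H4)2]2, diene enantiomer chosen for 1S, aq. KOH, dioxane) sets C1 under catalyst control and gives the C3 aldehyde F7. NaBH4 reduction of F7 gives 17.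

Step 13. What may go wrong: acylation of the azaenolate by the furan methyl ester in competition with alkylation, or partial epimerisation at C4 during the hydrazone hydrolysis of step 14. Fallback, from 17 back to 24: 17 is oxidised (Dess–Martin periodinane) to the C3 aldehyde F7 already described under step 8. Boron-mediated Evans syn-aldol reaction with (R)-4-benzyl-3-propanoyloxazolidin-2-one (Bu2BOTf, Et3N, CH2Cl2, −78 → 0 °C) gives the adduct F8, with the C4 methyl centre set by the auxiliary. The C3 hydroxyl is then removed by Barton–McCombie deoxygenation: 1,1'-thiocarbonyldiimidazole gives the imidazolyl thionocarbonate F9, and Bu3SnH/AIBN (toluene, 80 °C) gives the imide F10. LiBH4 (THF, 1 equiv. MeOH, 0 °C) cleaves the imide selectively to the primary alcohol F11, and Dess–Martin oxidation gives 24.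

**Further compounds**

F1 | step 17 | methyl 5-[(5R,8S,9S,13S)-14-(TBS-oxy)-9-(TBS-oxymethyl)-5,13-dimethyl-2-oxotetradec-3-yn-8-yl]furan-3-carboxylate (methyl ynone) | C[C@H](CO[Si](C)(C)C(C)(C)C)CCC[C@H](CO[Si](C)(C)C(C)(C)C)[C@H](CC[C@@H](C)C#CC(C)=O)c1cc(C(=O)OC)co1
F2 | step 17 | methyl (5R,8S)-4-acetyl-8-[(2S,6S)-1,7-bis(TBS-oxy)-6-methylheptan-2-yl]-3-hydroxy-5-methyl-5,6,7,8-tetrahydronaphthalene-2-carboxylate | C[C@H](CO[Si](C)(C)C(C)(C)C)CCC[C@H](CO[Si](C)(C)C(C)(C)C)[C@@H]1CC[C@@H](C)c2c1cc(C(=O)OC)c(O)c2C(C)=O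
F3 | step 8 | (2R,6S)-7-(TBS-oxy)-2-(hydroxymethyl)-6-methylheptanal | C[C@H](CO[Si](C)(C)C(C)(C)C)CCC[C@H](CO)C=O
F4 | step 8 | (2E,4S,8S)-9-(TBS-oxy)-4-(hydroxymethyl)-8-methylnon-2-enal | C[C@H](CO[Si](C)(C)C(C)(C)C)CCC[C@H](CO)/C=C/C=O
F5 | step 8 | (2E,4S,8S)-9-(TBS-oxy)-4-(TBS-oxymethyl)-8-methylnon-2-enal | C[C@H](CO[Si](C)(C)C(C)(C)C)CCC[C@H](CO[Si](C)(C)C(C)(C)C)/C=C/C=O
F6 | step 8 | methyl 5-(4,4,5,5-tetramethyl-1,3,2-dioxaborolan-2-yl)furan-3-carboxylate | COC(=O)c1coc(B2OC(C)(C)C(C)(C)O2)c1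
F7 | step 8 | methyl 5-[(3S,4S,8S)-9-(TBS-oxy)-4-(TBS-oxymethyl)-8-methyl-1-oxononan-3-yl]furan-3-carboxylate | C[C@H](CO[Si](C)(C)C(C)(C)C)CCC[C@H](CO[Si](C)(C)C(C)(C)C)[C@H](CC=O)c1cc(C(=O)OC)co1
F8 | step 13 | Evans syn-aldol adduct of F7: C3 hydroxyl (S), C4 methyl (R), N-acyl (R)-4-benzyloxazolidin-2-one | C[C@H](CO[Si](C)(C)C(C)(C)C)CCC[C@H](CO[Si](C)(C)C(C)(C)C)[C@H](C[C@H](O)[C@@H](C)C(=O)N1C(=O)OC[C@H]1Cc1ccccc1)c1cc(C(=O)OC)co1
F9 | step 13 | O-(imidazol-1-ylthiocarbonyl) derivative of F8 | C[C@H](CO[Si](C)(C)C(C)(C)C)CCC[C@H](CO[Si](C)(C)C(C)(C)C)[C@H](C[C@H](OC(=S)n1ccnc1)[C@@H](C)C(=O)N1C(=O)OC[C@H]1Cc1ccccc1)c1cc(C(=O)OC)co1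
F10 | step 13 | C3-deoxygenated N-acyl oxazolidinone (C4 R) | C[C@H](CO[Si](C)(C)C(C)(C)C)CCC[C@H](CO[Si](C)(C)C(C)(C)C)[C@H](CC[C@@H](C)C(=O)N1C(=O)OC[C@H]1Cc1ccccc1)c1cc(C(=O)OC)co1
F11 | step 13 | methyl 5-[(2R,5S,6S,10S)-11-(TBS-oxy)-6-(TBS-oxymethyl)-1-hydroxy-2,10-dimethylundecan-5-yl]furan-3-carboxylate | C[C@H](CO[Si](C)(C)C(C)(C)C)CCC[C@H](CO[Si](C)(C)C(C)(C)C)[C@H](CC[C@@H](C)CO)c1cc(C(=O)OC)co1
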